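I back west as the flask that ends with the most over-reaction product, and here is my quick reckoning.

| setting | noon | spring | autumn | dawn | west | north | south-west | north-east | east |
|---|---|---|---|---|---|---|---|---|---|
| substrate | 0.40 M | 0.56 M | 0.88 M | 0.40 M | 0.40 M (in portions, 3, over 15 h) | 0.40 M | 0.40 M | 0.40 M | 0.40 M (fed, over 15 h) |
| partner | 1 M | 1 M | 1 M | 1.5 M | 1.00 M | 1.00 M | 1.00 M | 1.00 M | 1.00 M |
| second reagent | 0.20 M | 0.20 M | 0.20 M | 0.20 M | 0.200 M | 0.200 M (fed, over 4.0 h) | 0.200 M | 0.200 M (fed, over 15 h) | 0.200 M |
| remark | run made earlier | run made earlier | run made earlier | run made earlier | first portion at the start, last at 15 h | all else is in the flask from the start; the feed brings no volume worth counting | everything together at the start | all else is in the flask from the start; the feed brings no volume worth counting | all else is in the flask from the start; the feed brings no volume worth counting |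
| time |  |  |  |  | 20 h | 20 h | 20 h | 20 h | 20 h |

- noon (time / h: over-reaction product / %, target / %): 3.00: 4.8, 36.8; 6.00: 4.9, 36.5; 10.0: 2.9, 37.3; 12.0: 3.4, 38.6; 15.0: 6.1, 39.2; 20.0: 5.3, 38.4
- spring (time / h: over-reaction product / %, target / %): 4.00: 2.9, 28.9; 8.00: 0.9, 27.8; 12.0: 2.8, 28.1; 15.0: 5.5, 29.1; 20.0: 5.8, 28.6; 25.0: 2.7, 31.5
- autumn (time / h: over-reaction product / %, target / %): 4.00: 1.0, 16.7; 8.00: 0, 19.2; 12.0: 0, 19.6; 15.0: 0, 20.3; 20.0: 3.3, 19.7; 25.0: 1.9, 19.4
- dawn (time / h: over-reaction product / %, target / %): 2.00: 4.4, 35.4; 4.00: 5.9, 38.1; 6.00: 4.0, 38.7; 12.0: 5.2, 41.8; 25.0: 3.9, 40.0

(standard deviation of a reading: 1 percentage point)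

- which flask leads in amount of over-reaction product, in percent of the substrate charged ("all alike" within 1.5 percentage points) (west / north / south-west / north-east / east / all alike)
- how much over-reaction product is there at the end, in percent of the substrate charged: west
- how much over-reaction product is there at the end, in percent of the substrate charged: north
- how much over-reaction product is there at the end, in percent of the substrate charged: south-west
- how much over-reaction product is there at the end, in percent of the substrate charged: north-east
- how much over-reaction product is there at the end, in percent of the substrate charged: east

- the analysis behind the earlier runs scatters by 1 percentage point, standard deviation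

I read the runs as a chain. Substrate, partner and second reagent give target, and second reagent then attacks target to give over-reaction product. Second reagent looks like the limiting reagent, so I carry one number, the reagent budget: second reagent charged per substrate charged, 50.0%. One target costs one second reagent and one over-reaction product costs two. So, late in these runs, target plus two times over-reaction product should match the budget. The last readings give 49.0% for noon against 50.0%, 36.9% for spring against 35.7%, and 23.2% for autumn against 22.7%.

The budget doesn't tell me the split, so I go to the readings. Noon's over-reaction readings average 4.57%, and I take that for south-west. In west, the first portion is 0.133 M against 0.200 M of second reagent, a local budget of 150%. The surplus over that portion is 16.7% of the whole charge, and each surplus second reagent can turn one target into one over-reaction product. I commit to west landing between noon's average and that mark. East has no portion to reckon on, so placing west above east is my judgement.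

Your hunch, the forecast, also names west. It gives 16% for west, 14% for east, and 4.6%, 4.6% and 4.6% for north, south-west and north-east, holding that “feeding the reagent changes nothing as long as it is finished by 20 h”.

The flasks give 10.9% for west, 3.54% for north, 5.11% for south-west, 3.13% for north-east and 8.89% for east, so west leads.

    substrate + partner → intermediate (k = 3.00 × 10⁻⁴ L mol⁻¹ s⁻¹)
    second reagent + intermediate → target (k = 0.00280 L mol⁻¹ s⁻¹)
    second reagent ⇌ dormant form (K = 1.10, k = 6.00 × 10⁻⁵ s⁻¹)
    second reagent + target → over-reaction product (k = 5.70 × 10⁻⁴ L mol⁻¹ s⁻¹)

In north-east at 0.726 h, second reagent goes to target 270 times as fast as to over-reaction product. The loss to over-reaction product in north-east is half done by 11.4 h. In west at 20.0 h, target, two times over-reaction product, dormant form and free second reagent together stand at 50.0% against the budget of 50.0%. A neighbour of north-east with 0.34 M of second reagent has a budget of 85.0%, and the same count at 20.0 h, with 62.1% target and 10.8% over-reaction product in it, comes to 85.0%.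

Readings and results are simulated from invented constants; scatter was added.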